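**Plan**

- Retrosynthesis: the C4' hydroxyl of ring B is masked as a methyl ether and the C3'–CHO bond is cut. Ring B is then opened at C1'–C2' and C5'–C6', with the C5' oxygen traced back to a furan ring oxygen, and finally the O4–acyl bond to ring A is cut.
- Enabling feature: in ring B the oxygens on C2' and C5' are para, with the oxygenated C4' beside C5' and the only unsubstituted carbon at C3'. That is the imprint of a 2-siloxy-4-methoxyfuran. C1' (acyl-bearing) and C6' (methyl-bearing) are the two alkyne carbons of a but-2-ynoate already esterified to O4 of ring A.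
- Forward order: ring A is bought as atraric acid and acylated at O4 with but-2-ynoic acid. The furan comes from methyl tetronate. Ring B is built on the ester by cycloaddition and aromatisation, then formylated at C3' and demethylated at O4'.
- Stereochemistry: the target has no stereocentre. The two bridgehead centres of the cycloadduct are racemic, transient and erased on aromatisation.

Key step: step 3

Remark: primed locants refer to ring B (C1' carries the depside carbonyl, C2' OH, C3' CHO, C4' OH, C5' OH, C6' CH3) and unprimed locants to ring A, the methyl benzoate ring. Compounds 8–10 are electron-rich hydroquinones and would be handled under argon.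

**Route**

Step 1
Reactants: 1 methyl 2,4-dihydroxy-3,6-dimethylbenzoate (atraric acid); 2 but-2-ynoic acid
Product: 3 methyl 4-(but-2-ynoyloxy)-2-hydroxy-3,6-dimethylbenzoate
Conditions: DCC (1.1 equiv), DMAP (5 mol %), CH2Cl2, 0 °C to rt
Reagents that add atoms: none
Why: Steglich esterification, in which the small sp-hybridised acyl group should go to the C4 hydroxyl, the only phenol that is neither hydrogen-bonded to the ester carbonyl nor flanked by two substituents, while low temperature and catalytic DMAP limit conjugate addition to the ynoate.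

Step 2
Reactants: 4 4-methoxyfuran-2(5H)-one (methyl tetronate)
Product: 5 tert-butyl[(4-methoxyfuran-2-yl)oxy]dimethylsilane
Conditions: TBSOTf, Et3N, CH2Cl2, 0 °C; pentane extraction, used at once
Reagents that add atoms: tert-butyldimethylsilyl trifluoromethanesulfonate (TBSOTf), CC(C)(C)[Si](C)(C)OS(=O)(=O)C(F)(F)F
Why: Soft enolisation at C5 of the butenolide and O-silylation of the resulting dienolate should give the aromatic 2-siloxyfuran, the standard preparation of siloxyfurans from butenolides.

Step 3
Reactants: 3 methyl 4-(but-2-ynoyloxy)-2-hydroxy-3,6-dimethylbenzoate; 5 tert-butyl[(4-methoxyfuran-2-yl)oxy]dimethylsilane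
Product: 8 methyl 4-[(2,5-dihydroxy-4-methoxy-6-methylbenzoyl)oxy]-2-hydroxy-3,6-dimethylbenzoate, via oxanorbornadiene cycloadduct 6 (not isolated), via aryl silyl ether 7 (not isolated)
Conditions: 5 (2.5 equiv), toluene, 100 °C, sealed tube, argon; then HF·pyridine, THF, 0 °C to rt
Reagents that add atoms: none
Why: Furan 5 should add to the ynoate of 3 in an asynchronous (4+2) cycloaddition in which furan C5, the terminus pushed by both the siloxy and the methoxy oxygen, bonds first to the methyl-bearing beta carbon (C6') and the siloxy-bearing C2 then closes onto the alpha carbon (C1'), so the six-membered carbocycle of ring B closes by cycloaddition as the 7-oxanorbornadiene 6. The ketal-like C2'–O bridge bond of 6 then ionises to a cation stabilised by the siloxy oxygen and, through the C3'=C4' enol ether, by the methoxy group; the bridge oxygen stays on C5' and loss of the C5' hydrogen gives arene 7, whose silyl ether is removed by fluoride. The closest known reaction type is the Diels–Alder reaction of 2-siloxyfurans and 2-alkoxyfurans with acetylenic esters followed by opening of the oxygen bridge to para-oxygenated phenols. The two bridgehead stereocentres of 6 form as a racemate, are held cis by the bicycle and vanish on aromatisation, so no stereocontrol is required. The step needs the right orientation of the cycloaddition and the right direction of bridge opening; the first is secured by matching the doubly donor-activated furan C5 to the electrophilic beta carbon of the ynoate, the second by the much better stabilised cation at C2' than at C5'. The aryl ester makes the ynoate a better acceptor than an alkyl ester would, and the excess of 5 covers furan lost by proton transfer from the chelated ring A phenol.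

Step 4
Reactants: 8 methyl 4-[(2,5-dihydroxy-4-methoxy-6-methylbenzoyl)oxy]-2-hydroxy-3,6-dimethylbenzoate
Product: 9 methyl 4-[(3-formyl-2,5-dihydroxy-4-methoxy-6-methylbenzoyl)oxy]-2-hydroxy-3,6-dimethylbenzoate
Conditions: Cl2CHOMe, TiCl4 (excess), CH2Cl2, −20 to 0 °C; then aq. HCl
Reagents that add atoms: dichloromethyl methyl ether, COC(Cl)Cl; water, O
Why: Rieche formylation, in which the chloromethoxycarbenium ion generated by TiCl4 should substitute C3', the only unsubstituted carbon of ring B and the one ortho to both the titanium-bound C2' oxygen and the C4' methoxy group, whereas the lone ring A hydrogen at C5 lies meta to the ester on a ring whose only phenol is locked in a titanium salicylate chelate.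

Step 5
Reactants: 9 methyl 4-[(3-formyl-2,5-dihydroxy-4-methoxy-6-methylbenzoyl)oxy]-2-hydroxy-3,6-dimethylbenzoate
Product: 10 methyl 4-[(3-formyl-2,4,5-trihydroxy-6-methylbenzoyl)oxy]-2-hydroxy-3,6-dimethylbenzoate
Conditions: BCl3 (1 M in CH2Cl2, excess), CH2Cl2, −78 to 0 °C; then H2O
Reagents that add atoms: none
Why: Chelation-controlled Lewis acid ether cleavage, in which boron held between the aldehyde oxygen, the C5' phenoxide and the C4' methoxy oxygen activates that O–methyl bond for attack by chloride, while the methyl ester and the hindered aryl ester should survive at this temperature and the aryl borate is hydrolysed on work-up.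

**Compound list**

1 | methyl 2,4-dihydroxy-3,6-dimethylbenzoate (atraric acid) | COC(=O)c1c(C)cc(O)c(C)c1O | starting material
2 | but-2-ynoic acid | CC#CC(=O)O | starting material
3 | methyl 4-(but-2-ynoyloxy)-2-hydroxy-3,6-dimethylbenzoate | COC(=O)c1c(C)cc(OC(=O)C#CC)c(C)c1O | intermediate
4 | 4-methoxyfuran-2(5H)-one (methyl tetronate) | COC1=CC(=O)OC1 | starting material
5 | tert-butyl[(4-methoxyfuran-2-yl)oxy]dimethylsilane | COc1coc(O[Si](C)(C)C(C)(C)C)c1 | intermediate
6 | methyl 4-({1-[(tert-butyldimethylsilyl)oxy]-5-methoxy-3-methyl-7-oxabicyclo[2.2.1]hepta-2,5-diene-2-carbonyl}oxy)-2-hydroxy-3,6-dimethylbenzoate (racemic; the two bridgeheads are necessarily cis across the oxygen bridge) | COC(=O)c1c(C)cc(OC(=O)C2=C(C)C3OC2(O[Si](C)(C)C(C)(C)C)C=C3OC)c(C)c1O | intermediate (not isolated)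
7 | methyl 4-({2-[(tert-butyldimethylsilyl)oxy]-5-hydroxy-4-methoxy-6-methylbenzoyl}oxy)-2-hydroxy-3,6-dimethylbenzoate | COC(=O)c1c(C)cc(OC(=O)c2c(C)c(O)c(OC)cc2O[Si](C)(C)C(C)(C)C)c(C)c1O | intermediate (not isolated)
8 | methyl 4-[(2,5-dihydroxy-4-methoxy-6-methylbenzoyl)oxy]-2-hydroxy-3,6-dimethylbenzoate | COC(=O)c1c(C)cc(OC(=O)c2c(C)c(O)c(OC)cc2O)c(C)c1O | intermediate
9 | methyl 4-[(3-formyl-2,5-dihydroxy-4-methoxy-6-methylbenzoyl)oxy]-2-hydroxy-3,6-dimethylbenzoate | COC(=O)c1c(C)cc(OC(=O)c2c(C)c(O)c(OC)c(C=O)c2O)c(C)c1O | intermediate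
10 | methyl 4-[(3-formyl-2,4,5-trihydroxy-6-methylbenzoyl)oxy]-2-hydroxy-3,6-dimethylbenzoate | COC(=O)c1c(C)cc(OC(=O)c2c(C)c(O)c(O)c(C=O)c2O)c(C)c1O | target

**Step count**

Total steps: 5 (steps 1 and 2 are parallel branches).
Longest linear sequence: 4 steps (step 1 or step 2, then steps 3, 4 and 5).

**Steps most likely to fail**

Step 3. The beta-methyl ynoate may add too slowly, so that the siloxyfuran is used up by proton transfer from the ring A phenol or by open-chain Michael addition before the ring closes. The fallback replaces the ynoate by its more dienophilic allene isomer. It sets out from 1, which with but-3-ynoic acid, 2-chloro-1-methylpyridinium iodide and Et3N in CH2Cl2 (esterification with in situ isomerisation) should give methyl 4-(buta-2,3-dienoyloxy)-2-hydroxy-3,6-dimethylbenzoate F1. Furan 5 should add across the alpha,beta double bond of F1 in toluene at 40–60 °C with the same orientation, bonding to the central allene carbon through furan C5. This gives methyl 4-({1-[(tert-butyldimethylsilyl)oxy]-5-methoxy-3-methylidene-7-oxabicyclo[2.2.1]hept-5-ene-2-carbonyl}oxy)-2-hydroxy-3,6-dimethylbenzoate F2 as a racemic endo/exo mixture. Bridge opening at C2' and a proton shift from C5' to the exocyclic methylene (trace acid or Et3N) turn F2 into the aryl silyl ether 7, where the fallback rejoins the route; HF·pyridine then gives 8 as in step 3.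

Step 4. The formyl cation equivalent may attack C5 of ring A in competition with C3', or titanium chelation may slow substitution enough for the hydroquinone to degrade. The fallback abandons the Lewis acid electrophilic substitution for a phenoxide-templated hydroxymethylation with in situ hydride transfer (Casnati–Skattebøl ortho-formylation). It sets out from 8, which with MgCl2, Et3N and paraformaldehyde in THF at reflux under argon should be hydroxymethylated only ortho to a magnesium phenoxide. Ring A has no free ortho position, so the product should be methyl 4-{[2,5-dihydroxy-3-(hydroxymethyl)-4-methoxy-6-methylbenzoyl]oxy}-2-hydroxy-3,6-dimethylbenzoate F3, formed as its magnesium alkoxide and not isolated. Hydride transfer from F3 to a second formaldehyde should give 9, where the fallback rejoins the route.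

Step 5. The boron Lewis acid may cleave the depside ester or the methyl ester, or dealkylation at O4' may stop short. The fallback carries O4' as a benzyl ether from the start and ends with a neutral hydrogenolysis. It sets out from 3 and rejoins the route at 10.
- Tetronic acid would be O-benzylated under Mitsunobu conditions (BnOH, PPh3, DIAD) to 4-(benzyloxy)furan-2(5H)-one F4.
- F4 would be silylated as in step 2 to {[4-(benzyloxy)furan-2-yl]oxy}(tert-butyl)dimethylsilane F5.
- Heating F5 with 3 as in step 3 should give methyl 4-({5-(benzyloxy)-1-[(tert-butyldimethylsilyl)oxy]-3-methyl-7-oxabicyclo[2.2.1]hepta-2,5-diene-2-carbonyl}oxy)-2-hydroxy-3,6-dimethylbenzoate F6, which should open to methyl 4-({4-(benzyloxy)-2-[(tert-butyldimethylsilyl)oxy]-5-hydroxy-6-methylbenzoyl}oxy)-2-hydroxy-3,6-dimethylbenzoate F7.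
- HF·pyridine should then give methyl 4-{[4-(benzyloxy)-2,5-dihydroxy-6-methylbenzoyl]oxy}-2-hydroxy-3,6-dimethylbenzoate F8.
- Rieche formylation as in step 4 should give methyl 4-{[4-(benzyloxy)-3-formyl-2,5-dihydroxy-6-methylbenzoyl]oxy}-2-hydroxy-3,6-dimethylbenzoate F9.
- Brief hydrogenolysis of F9 (H2, 1 atm, Pd/C, EtOAc, rt) should give 10.

**Further compounds**

F1 | step 3 | methyl 4-(buta-2,3-dienoyloxy)-2-hydroxy-3,6-dimethylbenzoate | COC(=O)c1c(C)cc(OC(=O)C=C=C)c(C)c1O
F2 | step 3 | methyl 4-({1-[(tert-butyldimethylsilyl)oxy]-5-methoxy-3-methylidene-7-oxabicyclo[2.2.1]hept-5-ene-2-carbonyl}oxy)-2-hydroxy-3,6-dimethylbenzoate (racemic, endo/exo mixture) | COC(=O)c1c(C)cc(OC(=O)C2C(=C)C3OC2(O[Si](C)(C)C(C)(C)C)C=C3OC)c(C)c1O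
F3 | step 4 | methyl 4-{[2,5-dihydroxy-3-(hydroxymethyl)-4-methoxy-6-methylbenzoyl]oxy}-2-hydroxy-3,6-dimethylbenzoate | COC(=O)c1c(C)cc(OC(=O)c2c(C)c(O)c(OC)c(CO)c2O)c(C)c1O
F4 | step 5 | 4-(benzyloxy)furan-2(5H)-one | O=C1C=C(OCc2ccccc2)CO1
F5 | step 5 | {[4-(benzyloxy)furan-2-yl]oxy}(tert-butyl)dimethylsilane | CC(C)(C)[Si](C)(C)Oc1cc(OCc2ccccc2)co1
F6 | step 5 | methyl 4-({5-(benzyloxy)-1-[(tert-butyldimethylsilyl)oxy]-3-methyl-7-oxabicyclo[2.2.1]hepta-2,5-diene-2-carbonyl}oxy)-2-hydroxy-3,6-dimethylbenzoate (racemic) | COC(=O)c1c(C)cc(OC(=O)C2=C(C)C3OC2(O[Si](C)(C)C(C)(C)C)C=C3OCc2ccccc2)c(C)c1O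
F7 | step 5 | methyl 4-({4-(benzyloxy)-2-[(tert-butyldimethylsilyl)oxy]-5-hydroxy-6-methylbenzoyl}oxy)-2-hydroxy-3,6-dimethylbenzoate | COC(=O)c1c(C)cc(OC(=O)c2c(C)c(O)c(OCc3ccccc3)cc2O[Si](C)(C)C(C)(C)C)c(C)c1O
F8 | step 5 | methyl 4-{[4-(benzyloxy)-2,5-dihydroxy-6-methylbenzoyl]oxy}-2-hydroxy-3,6-dimethylbenzoate | COC(=O)c1c(C)cc(OC(=O)c2c(C)c(O)c(OCc3ccccc3)cc2O)c(C)c1O
F9 | step 5 | methyl 4-{[4-(benzyloxy)-3-formyl-2,5-dihydroxy-6-methylbenzoyl]oxy}-2-hydroxy-3,6-dimethylbenzoate | COC(=O)c1c(C)cc(OC(=O)c2c(C)c(O)c(OCc3ccccc3)c(C=O)c2O)c(C)c1O
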